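**Plan**

1. Bonds cut, in order: O7–S and O3'–S, then C4a–C5 of ring A, then C6–C7 and C7–C8 of the side chain, then O1–C8a and C2–C3 of ring C. This leads back to a protected methyl protocatechuate, acetylacetone, CO2 and a malonate half-ester.
2. Enabling feature: in ring A, oxygen sits on C5, C7 and C8a, every second carbon, as in a folded acetate chain. C4a is the α-carbon of the dienolate that ring C (a 2-aryl-4-pyranone) forms when the C8 methylene on C8a is deprotonated. Ring A is therefore an intramolecular C-acylation of ring C by a C5 ester.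
3. Forward order: ring B is bought and ring C is closed from a 1,3,5-triketone. Its C8 methyl group is extended by C7 (CO2) and C6–C5 (malonate), and ring A is closed and aromatised last.
4. Sulfate sites: 4'-O carries benzyl and 3'-O carries allyl from the outset. After deallylation only 7-OH and 3'-OH are free and unchelated, so one sulfation serves both and hydrogenolysis ends the route.
5. Stereochemistry: the target is achiral, with no stereocentre and no configurable double bond, so nothing has to be set.

Key step: step 7

Assumption: the target has no stereogenic element, so no enantioselective step is needed; the hydrogen sulfate form drawn is liberated only in the last operation, and all earlier sulfates are handled as triethylammonium salts.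

**Step 1**
Reactants: 1 methyl 3,4-dihydroxybenzoate; 2 benzyl bromide
Product: 3 methyl 4-(benzyloxy)-3-hydroxybenzoate
Conditions: BnBr (1.0 equiv), K2CO3 (1.0 equiv), DMF, 0 °C → rt
Reagents that add atoms: benzyl bromide (2), BrCc1ccccc1
Why: Williamson etherification under stoichiometric control: the 4-OH is para to the ester and is the more acidic phenol, so one equivalent of carbonate ionises it first and one equivalent of benzyl bromide should cap it, the usual outcome with 3,4-dihydroxybenzoates.

**Step 2**
Reactants: 3 methyl 4-(benzyloxy)-3-hydroxybenzoate; 4 allyl bromide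
Product: 5 methyl 3-(allyloxy)-4-(benzyloxy)benzoate
Conditions: allyl bromide, K2CO3, DMF, 50 °C
Reagents that add atoms: allyl bromide (4), C=CCBr
Why: Williamson etherification of the only phenol left; the allyl ether withstands the hydride, amide and acid steps ahead and can later be removed by Pd(0) without touching the benzyl ether.

**Step 3**
Reactants: 5 methyl 3-(allyloxy)-4-(benzyloxy)benzoate; 6 acetylacetone
Product: 7 1-[3-(allyloxy)-4-(benzyloxy)phenyl]hexane-1,3,5-trione (drawn as the triketo tautomer)
Conditions: NaH (4 equiv), DME, reflux; then 1 M HCl, 0 °C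
Reagents that add atoms: acetylacetone (6), CC(=O)CC(C)=O
Why: Claisen acylation of a 1,3-diketone dianion: with excess NaH the terminal methyl carbon of acetylacetone is the reactive nucleophile, the aryl ester cannot enolise, and the triketone is withdrawn from the equilibrium as its polyanion.

**Step 4**
Reactants: 7 1-[3-(allyloxy)-4-(benzyloxy)phenyl]hexane-1,3,5-trione
Product: 8 2-[3-(allyloxy)-4-(benzyloxy)phenyl]-6-methyl-4H-pyran-4-one
Conditions: p-TsOH·H2O (10 mol %), toluene, reflux, Dean–Stark
Reagents that add atoms: none
Why: Acid-catalysed cyclodehydration of a 1,3,5-triketone, in which the enol oxygen of one terminal carbonyl adds to the other and water is lost; only one 4-pyranone can arise and catalytic sulfonic acid leaves both aryl ethers intact.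

**Step 5**
Reactants: 8 2-[3-(allyloxy)-4-(benzyloxy)phenyl]-6-methyl-4H-pyran-4-one; 9 carbon dioxide
Product: 11 {6-[3-(allyloxy)-4-(benzyloxy)phenyl]-4-oxo-4H-pyran-2-yl}acetic acid, via lithium dienolate 10 (not isolated)
Conditions: LiHMDS (1.1 equiv), THF, −78 °C; CO2 (g), −78 → 0 °C; then 1 M HCl, 0 °C
Reagents that add atoms: carbon dioxide (9), O=C=O; lithium hexamethyldisilazide, [Li+].C[Si](C)(C)[N-][Si](C)(C)C (supplies only the lithium of 10)
Why: Lateral (vinylogous) metalation of a 2-methyl-4-pyranone followed by carboxylation at the exocyclic γ-carbon, the normal site of intermolecular attack; the lithium carboxylate formed is too weak an acid to quench unreacted dienolate, which is why CO2 is chosen over a chloroformate.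

**Step 6**
Reactants: 11 {6-[3-(allyloxy)-4-(benzyloxy)phenyl]-4-oxo-4H-pyran-2-yl}acetic acid; 12 potassium methyl malonate
Product: 14 methyl 4-{6-[3-(allyloxy)-4-(benzyloxy)phenyl]-4-oxo-4H-pyran-2-yl}-3-oxobutanoate, via acyl imidazolide 13 (not isolated)
Conditions: CDI, THF, rt; then 12, MgCl2, Et3N, MeCN, rt → 40 °C; then 1 M HCl
Reagents that add atoms: potassium methyl malonate (12), COC(=O)CC(=O)[O-].[K+]; 1,1'-carbonyldiimidazole, O=C(n1ccnc1)n1ccnc1 (supplies only the imidazolyl group of 13)
Why: Masamune–Brooks decarboxylative Claisen condensation: the magnesium enolate of the malonate half-ester is C-acylated by the imidazolide and loses CO2, which gives the β-keto ester under near-neutral conditions that spare ring C.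

**Step 7**
Reactants: 14 methyl 4-{6-[3-(allyloxy)-4-(benzyloxy)phenyl]-4-oxo-4H-pyran-2-yl}-3-oxobutanoate
Product: 15 3'-O-allyl-4'-O-benzylluteolin, i.e. 2-[3-(allyloxy)-4-(benzyloxy)phenyl]-5,7-dihydroxy-4H-chromen-4-one
Conditions: DBU (3 equiv), dry MeCN (0.02 M), reflux; then 1 M HCl
Reagents that add atoms: none
Why: Proposed new method: DBU reversibly removes a proton from the C8 methylene, which lies between the C7 ketone and C8a of ring C, and the anion spreads over C8, C4a, O7 and O4, so that part of the charge sits on C4a while the ester, separated by the C6 methylene, remains a neutral electrophile (the C6-deprotonated tautomer is a resting state that equilibrates with it). C4a adds to the ester carbon C5 in a 6-(enolexo)-exo-trig closure, methoxide is expelled, and loss of the C4a proton plus enolisation at C5 and C7 delivers the phloroglucinol-type ring A, whose phenoxide cannot revert. The closest known reaction types are the base-induced Claisen aromatisation of 3,5,7-triketo esters to acylphloroglucinols and the Lacey–Dieckmann closure of stabilised 1,3-dicarbonyl anions onto esters; new here is acylation of a 4-pyranone dienolate at its α-carbon instead of the exocyclic γ-carbon. Regioselectivity is the only selectivity needed and ring size secures it: C8 or O7 attacking C5 would make a four-membered ring, and aldol attack of C6 on C4 would make a bicyclo[3.3.1] frame with a bridgehead C4a=C8a alkene. A non-nucleophilic amidine is preferred to an alkoxide so that ring C is not opened to a free tetraketo ester, which could fold in aldol modes, and so that retro-Claisen cleavage at C7 is suppressed. No stereocentre is created, and the allyl and benzyl ethers are inert to the base.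

**Step 8**
Reactants: 15 3'-O-allyl-4'-O-benzylluteolin
Product: 16 4'-O-benzylluteolin, i.e. 2-[4-(benzyloxy)-3-hydroxyphenyl]-5,7-dihydroxy-4H-chromen-4-one
Conditions: Pd(PPh3)4 (5 mol %), morpholine (5 equiv), THF, rt
Reagents that add atoms: none
Why: Tsuji–Trost-type deallylation: Pd(0) ionises the allyl aryl ether to a π-allyl complex and the 3'-phenoxide, and morpholine traps the allyl unit irreversibly, while the benzyl ether and the flavone are inert.

**Step 9**
Reactants: 16 4'-O-benzylluteolin; 17 sulfur trioxide–triethylamine complex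
Product: 18 bis(triethylammonium) 4'-O-benzylluteolin 7,3'-disulfate
Conditions: SO3·NEt3 (3 equiv), Et3N, DMA, 50 °C; Sephadex LH-20
Reagents that add atoms: sulfur trioxide–triethylamine complex (17), CC[N+](CC)(CC)S(=O)(=O)[O-]
Why: O-sulfation of phenols with an amine–sulfur trioxide complex: only 7-OH and 3'-OH are free and unchelated, 5-OH is tied to the C4 carbonyl by a strong hydrogen bond and 4'-O is benzylated, so a slight excess of reagent should stop at the 7,3'-disulfate.

**Step 10**
Reactants: 18 bis(triethylammonium) 4'-O-benzylluteolin 7,3'-disulfate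
Product: 20 luteolin 7,3'-disulfate (free acid form), via debenzylated triethylammonium salt 19 (not isolated)
Conditions: H2 (1 atm), 10% Pd/C, MeOH, rt; filter; then Dowex 50WX8 (H+ form), H2O, 0–5 °C; freeze-dry
Reagents that add atoms: none
Why: Catalytic hydrogenolysis of the benzyl aryl ether, which aryl sulfate salts and the flavone C2–C3 double bond tolerate, followed by cation exchange on a sulfonic acid resin that replaces triethylammonium by protons.

**Compound list**

1 | methyl 3,4-dihydroxybenzoate | COC(=O)c1ccc(O)c(O)c1 | starting material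
2 | benzyl bromide | BrCc1ccccc1 | starting material
3 | methyl 4-(benzyloxy)-3-hydroxybenzoate | COC(=O)c1ccc(OCc2ccccc2)c(O)c1 | intermediate
4 | allyl bromide | C=CCBr | starting material
5 | methyl 3-(allyloxy)-4-(benzyloxy)benzoate | COC(=O)c1ccc(OCc2ccccc2)c(OCC=C)c1 | intermediate
6 | acetylacetone | CC(=O)CC(C)=O | starting material
7 | 1-[3-(allyloxy)-4-(benzyloxy)phenyl]hexane-1,3,5-trione | CC(=O)CC(=O)CC(=O)c1ccc(OCc2ccccc2)c(OCC=C)c1 | intermediate
8 | 2-[3-(allyloxy)-4-(benzyloxy)phenyl]-6-methyl-4H-pyran-4-one | Cc1cc(=O)cc(-c2ccc(OCc3ccccc3)c(OCC=C)c2)o1 | intermediate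
9 | carbon dioxide | O=C=O | starting material
10 | lithium 6-[3-(allyloxy)-4-(benzyloxy)phenyl]-2-methylidene-2H-pyran-4-olate (not isolated) | [Li+].C=C1C=C([O-])C=C(c2ccc(OCc3ccccc3)c(OCC=C)c2)O1 | intermediate
11 | {6-[3-(allyloxy)-4-(benzyloxy)phenyl]-4-oxo-4H-pyran-2-yl}acetic acid | OC(=O)Cc1cc(=O)cc(-c2ccc(OCc3ccccc3)c(OCC=C)c2)o1 | intermediate
12 | potassium methyl malonate | COC(=O)CC(=O)[O-].[K+] | starting material
13 | 1-({6-[3-(allyloxy)-4-(benzyloxy)phenyl]-4-oxo-4H-pyran-2-yl}acetyl)imidazole (not isolated) | O=C(Cc1cc(=O)cc(-c2ccc(OCc3ccccc3)c(OCC=C)c2)o1)n1ccnc1 | intermediate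
14 | methyl 4-{6-[3-(allyloxy)-4-(benzyloxy)phenyl]-4-oxo-4H-pyran-2-yl}-3-oxobutanoate | COC(=O)CC(=O)Cc1cc(=O)cc(-c2ccc(OCc3ccccc3)c(OCC=C)c2)o1 | intermediate
15 | 3'-O-allyl-4'-O-benzylluteolin | O=c1cc(-c2ccc(OCc3ccccc3)c(OCC=C)c2)oc2cc(O)cc(O)c12 | intermediate
16 | 4'-O-benzylluteolin | O=c1cc(-c2ccc(OCc3ccccc3)c(O)c2)oc2cc(O)cc(O)c12 | intermediate
17 | sulfur trioxide–triethylamine complex | CC[N+](CC)(CC)S(=O)(=O)[O-] | starting material
18 | bis(triethylammonium) 4'-O-benzylluteolin 7,3'-disulfate | O=c1cc(-c2ccc(OCc3ccccc3)c(OS(=O)(=O)[O-])c2)oc2cc(OS(=O)(=O)[O-])cc(O)c12.CC[NH+](CC)CC.CC[NH+](CC)CC | intermediate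
19 | bis(triethylammonium) luteolin 7,3'-disulfate (not isolated) | O=c1cc(-c2ccc(O)c(OS(=O)(=O)[O-])c2)oc2cc(OS(=O)(=O)[O-])cc(O)c12.CC[NH+](CC)CC.CC[NH+](CC)CC | intermediate
20 | luteolin 7,3'-disulfate | O=c1cc(-c2ccc(O)c(OS(=O)(=O)O)c2)oc2cc(OS(=O)(=O)O)cc(O)c12 | target

**Totals**

Total step count: 10. Longest linear sequence: 10 steps, from 1.

**Steps most likely to fail**

**Step 7 (closure of ring A).**
- Risk: the doubly stabilised anion may be too poor a nucleophile at C4a. Intermolecular conjugate addition to a second pyranone ring, retro-Claisen loss of the acetate unit, or simple return of enolised material could then take over.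
- Fallback (known chemistry; ring A is bought and ring C is closed last): setting out from 5, saponification (LiOH, THF–MeOH–H2O) should give 3-(allyloxy)-4-(benzyloxy)benzoic acid F1. Oxalyl chloride with catalytic DMF in CH2Cl2 should then give 3-(allyloxy)-4-(benzyloxy)benzoyl chloride F2. The lithium polyanion of commercial 2,4,6-trihydroxyacetophenone (LiHMDS, 5 equiv, THF, −78 °C) is C-acylated by the chloride to 1-[3-(allyloxy)-4-(benzyloxy)phenyl]-3-(2,4,6-trihydroxyphenyl)propane-1,3-dione F3. Cyclodehydration (AcOH, cat. H2SO4, 95 °C) comes back to the route at 15.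

**Step 6 (two-carbon homologation).**
- Risk: the activated acyl group has a very acidic α-methylene. Enolisation to a ketene with self-condensation, or premature decarboxylation of the acid during activation, may outrun C-acylation of the magnesium malonate.
- Fallback (acyl Meldrum's acid route): setting out from 11, coupling with Meldrum's acid (DCC, DMAP, CH2Cl2, 0 °C) should give 5-({6-[3-(allyloxy)-4-(benzyloxy)phenyl]-4-oxo-4H-pyran-2-yl}acetyl)-2,2-dimethyl-1,3-dioxane-4,6-dione F4. Brief heating in methanol fragments it through the acylketene and comes back to the route at 14.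

**Step 9 (double sulfation).**
- Risk: incomplete sulfation at the hindered 3'-OH, over-sulfation at the chelated 5-OH, and loss of sulfate while the polar salts are purified.
- Fallback (protected sulfate diesters): setting out from 16, 2,2,2-trichloroethyl chlorosulfate (2.4 equiv), Et3N and DMAP in THF should give the neutral, chromatographable 4'-O-benzylluteolin 7,3'-bis(2,2,2-trichloroethyl sulfate) F5. Transfer hydrogenolysis (10% Pd/C, HCO2NH4, MeOH, rt) removes both trichloroethyl groups by reductive fragmentation and the benzyl ether in the same operation, giving diammonium luteolin 7,3'-disulfate F6. Passage through the H+ resin as in step 10 comes back to the route at 20.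

**Further compounds**

F1 | step 7 | 3-(allyloxy)-4-(benzyloxy)benzoic acid | OC(=O)c1ccc(OCc2ccccc2)c(OCC=C)c1
F2 | step 7 | 3-(allyloxy)-4-(benzyloxy)benzoyl chloride | ClC(=O)c1ccc(OCc2ccccc2)c(OCC=C)c1
F3 | step 7 | 1-[3-(allyloxy)-4-(benzyloxy)phenyl]-3-(2,4,6-trihydroxyphenyl)propane-1,3-dione | O=C(CC(=O)c1c(O)cc(O)cc1O)c1ccc(OCc2ccccc2)c(OCC=C)c1
F4 | step 6 | 5-({6-[3-(allyloxy)-4-(benzyloxy)phenyl]-4-oxo-4H-pyran-2-yl}acetyl)-2,2-dimethyl-1,3-dioxane-4,6-dione | CC1(C)OC(=O)C(C(=O)Cc2cc(=O)cc(-c3ccc(OCc4ccccc4)c(OCC=C)c3)o2)C(=O)O1
F5 | step 9 | 4'-O-benzylluteolin 7,3'-bis(2,2,2-trichloroethyl sulfate) | O=c1cc(-c2ccc(OCc3ccccc3)c(OS(=O)(=O)OCC(Cl)(Cl)Cl)c2)oc2cc(OS(=O)(=O)OCC(Cl)(Cl)Cl)cc(O)c12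
F6 | step 9 | diammonium luteolin 7,3'-disulfate | O=c1cc(-c2ccc(O)c(OS(=O)(=O)[O-])c2)oc2cc(OS(=O)(=O)[O-])cc(O)c12.[NH4+].[NH4+]
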